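## Retrosynthetic overview

1. The cyclopentane (ring B) is cut at the bond between the spiro dione carbon and CH(iPr) (Conia-ene retron: dione enol plus Me2C=CH– tether). The cyclohexenedione (ring A) is cut at the C(=O)–CMe2 bond (acylketene plus enol ether). This leaves one acyclic β-keto ester, from which a single thermal operation closes ring A first and then ring B.
2. The β-keto ester is assembled from three pieces: a pinanylidene acetate, a homoprenyl Grignard reagent (conjugate addition creates the quaternary pinane carbon) and a 3-methoxycyclobutenone that acts as a ring-opening acyl donor with OMe, Me and CHMe2 already in place.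
3. The pinanylidene acetate comes from nopinone, which comes from (+)-β-pinene and then (+)-α-pinene (chiral pool; the bicyclo[3.1.1]heptane is never built or broken).
4. The cyclobutenone comes from dimethylketene and 1-methoxypropyne by [2+2] cycloaddition.
5. Ring order: pinane (bought), cyclobutenone (made, then opened), ring A, ring B.

Assumption: the SMILES is taken as drawn (pinane core of the (1R,5R)-(+)-pinene series, spiro dione carbon cis to the gem-dimethyl bridge), and the (+)-α-pinene used is of ≥97% ee.

## Route

Step 1
Reactants: 1 (1R,5R)-(+)-α-pinene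
Product: 4 (1R,5R)-(+)-β-pinene, via (pin-2-en-10-yl)potassium 2 (not isolated), via potassium trimethoxy(pin-2-en-10-yl)borate 3 (not isolated)
Conditions: n-BuLi, KOt-Bu, hexane, rt, 48 h; B(OMe)3, Et2O, −78 °C to rt; 3 M HCl
Reagents that add atoms: none
Why: Schlosser-base metalation of the C10 methyl gives the allylpotassium, borylation at C10 follows, and protonolysis of the allylborate with allylic transposition (SE2′) puts H on C3 and leaves the exocyclic alkene (the known contrathermodynamic α- to β-pinene isomerization); C1 and C5 are not touched.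

Step 2
Reactants: 4 (1R,5R)-(+)-β-pinene
Product: 6 (1S,5R)-(−)-nopinone, via secondary ozonide 5 (not isolated)
Conditions: O3, CH2Cl2, −78 °C; Me2S, −78 °C to rt
Reagents that add atoms: ozone, [O-][O+]=O
Why: Ozonolysis with reductive work-up (Criegee mechanism) cleaves the 1,1-disubstituted alkene to the ketone without touching the bridgehead stereocentres (the C1 descriptor changes only through CIP priorities).

Step 3
Reactants: 6 (1S,5R)-(−)-nopinone; 7 tert-butyl 2-(diethoxyphosphoryl)acetate
Product: 8 tert-butyl 2-[(1S,5R)-6,6-dimethylbicyclo[3.1.1]heptan-2-ylidene]acetate (E/Z mixture)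
Conditions: NaH, THF, 0 °C to reflux, 24 h
Reagents that add atoms: none
Why: Horner–Wadsworth–Emmons olefination of the ketone with the stabilised phosphonate anion; the E/Z mixture does not matter because the ring carbon becomes sp3 in step 6 and the α-carbon is planarised again in step 7.

Step 4
Reactants: 9 2-chloro-1,1-dimethoxyethane
Product: 11 1-methoxyprop-1-yne, via sodium methoxyethynide 10 (not isolated)
Conditions: NaNH2 (3 equiv), liq. NH3, −33 °C; MeI, −40 °C; H2O work-up
Reagents that add atoms: iodomethane, CI
Why: NaNH2 effects double elimination (HCl, then MeOH) from the chloroacetal to the sodium alkoxyethynide, which is C-methylated by MeI (the classical alkoxyacetylene synthesis); no stereocentre is formed.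

Step 5
Reactants: 12 2-methylpropanoyl chloride; 11 1-methoxyprop-1-yne
Product: 14 3-methoxy-2,4,4-trimethylcyclobut-2-en-1-one, via dimethylketene 13 (not isolated)
Conditions: Et3N, Et2O, reflux, 24 h
Reagents that add atoms: none
Why: Dehydrochlorination gives dimethylketene, which undergoes a regioselective thermal [2+2] cycloaddition with the ynol ether (the nucleophilic methyl-bearing alkyne carbon bonds to the ketene carbonyl carbon) to give the 3-alkoxycyclobutenone; no stereocentre is formed.

Step 6
Reactants: 8 tert-butyl 2-[(1S,5R)-6,6-dimethylbicyclo[3.1.1]heptan-2-ylidene]acetate; 15 5-bromo-2-methylpent-2-ene; 14 3-methoxy-2,4,4-trimethylcyclobut-2-en-1-one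
Product: 19 tert-butyl 2-[2-(4-methylpent-3-en-1-yl)-6,6-dimethylbicyclo[3.1.1]heptan-2-yl]-5-methoxy-4,6-dimethyl-3-oxohept-4-enoate (homoprenyl chain trans to the gem-dimethyl bridge; epimer mixture at the ester α-carbon), via Grignard reagent 16 (not isolated), via silyl ketene acetal 17 (not isolated), via lithium ester enolate 18 (not isolated)
Conditions: 15, Mg, THF, rt; 8, CuBr·SMe2 (10 mol %), TMSCl, THF, −78 to −20 °C; MeLi, 0 °C; 14, −78 to 0 °C; aq. NH4Cl
Reagents that add atoms: none
Why: Proposed new method: the copper-catalysed, TMSCl-accelerated conjugate addition (known) attacks the exocyclic enoate from the face opposite the gem-dimethyl bridge, the same facial preference as Grignard addition to nopinone or hydroboration of β-pinene, so the new quaternary carbon carries the homoprenyl chain trans and the acetate carbon cis to that bridge; the lithium enolate regenerated with MeLi then adds 1,2 to the strained, non-enolisable cyclobutenone, and the resulting cyclobutenoxide undergoes oxyanion-accelerated 4π-electrocyclic ring opening to a dienolate that is quenched by the acidic α-H, a net C-acylation delivering the β-methoxy enone, the closest known chemistry being conjugate addition–enolate trapping and organolithium addition/ring opening of cyclobutenones.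

Step 7
Reactants: 19 tert-butyl 2-[2-(4-methylpent-3-en-1-yl)-6,6-dimethylbicyclo[3.1.1]heptan-2-yl]-5-methoxy-4,6-dimethyl-3-oxohept-4-enoate
Product: 23 CNP0307059.1, via acylketene 20 (not isolated), via enol ether acylketene tautomer 21 (not isolated), via 2-alkyl-1,3-dione 22 (not isolated)
Conditions: Ph2O (0.01 M), 150 °C, 2 h; then 240 °C, 12 h
Reagents that add atoms: none
Why: Proposed new method: the α-H β-keto tert-butyl ester loses t-BuOH to give acylketene 20 (known thermal acylketene generation), the γ-H of its β-methoxy enone shifts (1,5-H shift, then reketonisation) to give the tetrasubstituted enol ether 21, whose nucleophilic CMe2 carbon C-acylates the ketene in a six-membered mode (O-acylation is excluded because that oxygen is methylated) to give the enolised dione 22 = ring A, and at 240 °C 22 undergoes a Conia-ene reaction (enol carbon to the proximal alkene carbon, enol H to CMe2, which becomes iPr) = ring B; the concerted six-membered ene transition state forces iPr cis to the H-donating carbonyl, the donor is expected to be the less hindered and more nucleophilic enol of the carbonyl next to C(Me)= and not the one next to CMe2, and the assembly is expected to sit on the cyclopentane face away from bridgehead C1, which together set the spiro carbon and the CH(iPr) carbon as in 23, the closest known reactions being acylketene trapping by enol ethers and the thermal Conia-ene spirocyclisation of 2-alkenyl-1,3-diones.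

## Compound list

1 | (1R,5R)-(+)-α-pinene (2,6,6-trimethylbicyclo[3.1.1]hept-2-ene) | CC1=CC[C@@H]2C[C@H]1C2(C)C | starting material
2 | (pin-2-en-10-yl)potassium (1 metalated at the C10 methyl) | [K]CC1=CC[C@@H]2C[C@H]1C2(C)C | intermediate
3 | potassium trimethoxy(pin-2-en-10-yl)borate | CO[B-](OC)(OC)CC1=CC[C@@H]2C[C@H]1C2(C)C.[K+] | intermediate
4 | (1R,5R)-(+)-β-pinene (6,6-dimethyl-2-methylidenebicyclo[3.1.1]heptane) | C=C1CC[C@@H]2C[C@H]1C2(C)C | intermediate
5 | secondary ozonide of 4 (spiro 1,2,4-trioxolane at pinane C2, epimer mixture there) | C1OC2(OO1)CC[C@@H]3C[C@H]2C3(C)C | intermediate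
6 | (1S,5R)-(−)-nopinone (6,6-dimethylbicyclo[3.1.1]heptan-2-one) | O=C1CC[C@@H]2C[C@H]1C2(C)C | intermediate
7 | tert-butyl 2-(diethoxyphosphoryl)acetate | CCOP(=O)(CC(=O)OC(C)(C)C)OCC | starting material
8 | tert-butyl 2-[(1S,5R)-6,6-dimethylbicyclo[3.1.1]heptan-2-ylidene]acetate (E/Z mixture) | CC(C)(C)OC(=O)C=C1CC[C@@H]2C[C@H]1C2(C)C | intermediate
9 | 2-chloro-1,1-dimethoxyethane | COC(CCl)OC | starting material
10 | sodium methoxyethynide | COC#C[Na] | intermediate
11 | 1-methoxyprop-1-yne | CC#COC | intermediate
12 | 2-methylpropanoyl chloride | CC(C)C(=O)Cl | starting material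
13 | dimethylketene | CC(C)=C=O | intermediate
14 | 3-methoxy-2,4,4-trimethylcyclobut-2-en-1-one | COC1=C(C)C(=O)C1(C)C | intermediate
15 | 5-bromo-2-methylpent-2-ene | CC(C)=CCCBr | starting material
16 | (4-methylpent-3-en-1-yl)magnesium bromide | CC(C)=CCC[Mg]Br | intermediate
17 | tert-butyl trimethylsilyl ketene acetal of the conjugate adduct (pinane C2 quaternary: homoprenyl trans, ketene-acetal carbon cis to the gem-dimethyl bridge; bridgeheads as in 1) | CC(C)(C)OC(O[Si](C)(C)C)=C[C@@]1(CCC=C(C)C)CC[C@@H]2C[C@H]1C2(C)C | intermediate
18 | lithium enolate of tert-butyl 2-[2-(4-methylpent-3-en-1-yl)-6,6-dimethylbicyclo[3.1.1]heptan-2-yl]acetate (same pinane configuration as 17) | CC(C)(C)OC(O[Li])=C[C@@]1(CCC=C(C)C)CC[C@@H]2C[C@H]1C2(C)C | intermediate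
19 | tert-butyl 2-[2-(4-methylpent-3-en-1-yl)-6,6-dimethylbicyclo[3.1.1]heptan-2-yl]-5-methoxy-4,6-dimethyl-3-oxohept-4-enoate (pinane as in 17; epimers at the ester α-carbon; enol ether E/Z not fixed) | CC(C)(C)OC(=O)C(C(=O)C(C)=C(OC)C(C)C)[C@@]1(CCC=C(C)C)CC[C@@H]2C[C@H]1C2(C)C | intermediate
20 | acylketene from 19 by loss of t-BuOH: 2-(pinan-2-yl)-5-methoxy-4,6-dimethylhepta-1,4-diene-1,3-dione (pinane as in 17) | O=C=C(C(=O)C(C)=C(OC)C(C)C)[C@@]1(CCC=C(C)C)CC[C@@H]2C[C@H]1C2(C)C | intermediate
21 | deconjugated tautomer of 20: 2-(pinan-2-yl)-5-methoxy-4,6-dimethylhepta-1,5-diene-1,3-dione (tetrasubstituted enol ether; C4 epimers) | O=C=C(C(=O)C(C)C(OC)=C(C)C)[C@@]1(CCC=C(C)C)CC[C@@H]2C[C@H]1C2(C)C | intermediate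
22 | 5-methoxy-4,6,6-trimethyl-2-[2-(4-methylpent-3-en-1-yl)-6,6-dimethylbicyclo[3.1.1]heptan-2-yl]cyclohex-4-ene-1,3-dione (ring A closed; largely enolised at C2; pinane as in 17) | COC1=C(C)C(=O)C(C(=O)C1(C)C)[C@@]1(CCC=C(C)C)CC[C@@H]2C[C@H]1C2(C)C | intermediate
23 | CNP0307059.1: 4''-methoxy-3'',5'',5'',6,6-pentamethyl-3'-(propan-2-yl)dispiro[bicyclo[3.1.1]heptane-2,1'-cyclopentane-2',1''-cyclohex[3]ene]-2'',6''-dione; spiro dione carbon cis and ring-B CH2 trans to the gem-dimethyl bridge; on the cyclopentane, iPr, the enone carbonyl and pinane C3 on one face, the CMe2-flanked carbonyl and pinane C1 on the other | COC1=C(C)C(=O)[C@@]2(C(=O)C1(C)C)[C@@H](C(C)C)CC[C@@]21CC[C@@H]2C[C@H]1C2(C)C | target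

## Step count and risks

Total step count: 7. Longest linear sequence: 5 (steps 1, 2, 3, 6, 7).

The three steps most likely to fail:

**Step 7.** The ring-A closure depends on an unprecedented tautomerisation/C-acylation of an acylketene, and the acidic dione 22 could protonate the alkene or give the spiro epimer in the ene step. The fallback sets out from 19 and comes back at 23, closing the rings in the opposite order by radical and anionic chemistry. Mn(OAc)3 and Cu(OAc)2 in MeOH/AcOH oxidise the β-keto ester to its α-radical, which cyclises 5-exo onto the trisubstituted alkene; oxidation of the tertiary radical gives the spiro cyclopentane β-keto ester with an isopropenyl group F1 (diastereomers separated). Because the ester of F1 has no α-H, KHMDS in THF deprotonates the γ-CH of the β-methoxy enone, and a vinylogous Dieckmann closure on the tert-butyl ester gives the isopropenyl analogue of the target F2. H2 over Pd/C in EtOAc reduces only the isopropenyl group and returns to 23.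

**Step 6.** The conjugate addition must create a quaternary centre next to a bridgehead, and the hindered enolate must then add to a hindered ketone. The fallback sets out from 6 and comes back at 17, using a far stronger acceptor and a neutral acylation. Knoevenagel condensation of 6 with Meldrum's acid (TiCl4, pyridine, THF) gives the alkylidene Meldrum's acid F3. Grignard reagent 16 with CuBr·SMe2 adds to it from the same face to give the substituted Meldrum's acid F4. Heating F4 with t-BuOH in toluene opens and decarboxylates it to the saturated tert-butyl ester F5. LDA and TMSCl convert F5 into 17, which is then acylated thermally (toluene, 110 °C) by the vinylketene formed from 14 by ring opening; mild aqueous work-up gives 19.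

**Step 5.** Dimethylketene forms slowly from the acid chloride and may dimerise before it meets the volatile ynol ether. The fallback sets out from 11 and comes back at 14, replacing the ketene by a keteniminium ion. 1-Chloro-N,N,2-trimethylprop-1-en-1-amine and AgBF4 in CH2Cl2 give tetramethylketeniminium tetrafluoroborate, which adds [2+2] to 11 with the same regiochemistry to give the cyclobuteniminium salt F6. Aqueous NaHCO3 hydrolyses F6 to 14.

## Further compounds

F1 | step 7 | tert-butyl 1-(3-methoxy-2,4-dimethylpent-2-enoyl)-2-(prop-1-en-2-yl)spiro[cyclopentane-3,2'-pinane]-1-carboxylate (configuration as in 23, ketone cis to isopropenyl) | CC(C)C(OC)=C(C)C(=O)[C@@]2(C(=O)OC(C)(C)C)[C@@H](C(C)=C)CC[C@@]21CC[C@@H]2C[C@H]1C2(C)C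
F2 | step 7 | isopropenyl analogue of 23 (prop-1-en-2-yl in place of propan-2-yl, all stereocentres as in 23) | COC1=C(C)C(=O)[C@@]2(C(=O)C1(C)C)[C@@H](C(C)=C)CC[C@@]21CC[C@@H]2C[C@H]1C2(C)C
F3 | step 6 | 5-[(1S,5R)-6,6-dimethylbicyclo[3.1.1]heptan-2-ylidene]-2,2-dimethyl-1,3-dioxane-4,6-dione | CC1(C)OC(=O)C(=C2CC[C@@H]3C[C@H]2C3(C)C)C(=O)O1
F4 | step 6 | 2,2-dimethyl-5-[2-(4-methylpent-3-en-1-yl)-6,6-dimethylbicyclo[3.1.1]heptan-2-yl]-1,3-dioxane-4,6-dione (homoprenyl trans to the gem-dimethyl bridge) | CC1(C)OC(=O)C(C(=O)O1)[C@@]1(CCC=C(C)C)CC[C@@H]2C[C@H]1C2(C)C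
F5 | step 6 | tert-butyl 2-[2-(4-methylpent-3-en-1-yl)-6,6-dimethylbicyclo[3.1.1]heptan-2-yl]acetate (homoprenyl trans to the gem-dimethyl bridge) | CC(C)(C)OC(=O)C[C@@]1(CCC=C(C)C)CC[C@@H]2C[C@H]1C2(C)C
F6 | step 5 | 3-methoxy-N,N,2,4,4-pentamethylcyclobut-2-en-1-iminium tetrafluoroborate | COC1=C(C)C(=[N+](C)C)C1(C)C.F[B-](F)(F)F
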